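The easy step comes first: 0.200 M of reagent on 0.10 M of substrate is the ratio in which the side reaction consumes them, so one remaining fraction can stand for both while little sits in target.

the same everywhere: substrate 0.10 M; reagent 0.200 M; time 30 min

| charge | temperature |
|---|---|
| theta | 150 °C |
| gamma | 110 °C |
| beta | 130 °C |
| delta | 90 °C |

    target ⇌ isomer of the product (K1 = 0.10, k1 = 0.0070 s⁻¹, Ea1 = 107 kJ mol⁻¹, ΔH1 = −86.0 kJ mol⁻¹)
    substrate + 2 reagent → side product (k2 = 0.50 M⁻² s⁻¹, Ea2 = 55.0 kJ mol⁻¹)
    substrate + reagent ⇌ target (K3 = 19 M⁻¹, k3 = 0.65 M⁻¹ s⁻¹, Ea3 = 57.0 kJ mol⁻¹, ΔH3 = −43.0 kJ mol⁻¹)
    (constants at 110 °C)

- two of one species on the left: rate k times its square, two consumed each time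
- at 110 °C the constants are as listed, elsewhere as the activation energies and enthalpies make them

- the flask that comes out highest in amount of target, in percent of the substrate charged, or "all alike" when all lie within 1.5 percentage points (theta / gamma / beta / delta / all alike)
- target at the end, in percent of the substrate charged, theta
- target at the end, in percent of the substrate charged, gamma
- target at the end, in percent of the substrate charged, beta
- target at the end, in percent of the substrate charged, delta

My bench rule treats the addition as a fast pre-equilibrium and the side reaction as the rate-limiting drain. In theta the drain starts at 0.14 of the forward addition rate, so the addition can keep up with it there. Let k be the rate constant of the drain, c the reagent charge, and f the remnant, the fraction of substrate still free, which the rule takes to be the fraction of reagent still free as well. Then f falls at k times c squared times the cube of f, and this integrates to one over f squared equals 1 plus 2 times k times c squared times t.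

For theta, k is 5.11 times its listed value and the addition constant K is 5.30 M⁻¹. The remnant at 30 min is therefore 5.20%. Target, as a share of the substrate charged, is K times c times f squared, which gives 0.287%. The same reckoning gives 5.21% for gamma and 1.14% for beta. For delta it gives 27.7%, so I commit to delta as highest.

The border of the rule is the ratio of target to free substrate, K times [reagent], which the rule needs to be small. At the end of theta it is 0.0552, and at the end of gamma 0.445. In delta the remnant is 18.6% and the ratio is 1.49, more than one. Delta therefore lies past the border, and that ratio is what I watch on a repeat.

The forecast names delta, with 0.3% for theta, 9.3% for gamma, 1.6% for beta and 35% for delta, on the grounds that “Heating weakens the exothermic binding and speeds the drain”.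

The simulation gives delta as highest, with 0.324% for theta, 9.08% for gamma, 1.52% for beta and 32.8% for delta.

In theta the drain ran early, with half of its turnover done by 0.504 min and 97% done by 15.0 min, and substrate and reagent ended at 5.45% and 5.61% of their charges beside my remnant of 5.20%. In delta, past the border, side product stands at 40.4% of the substrate charged against the 81.4% that the remnant allots to it, while target holds 32.8%, isomer 15.8% and free substrate 11.0%.

For theta read at 2.0 h, the remnant gives 2.60% substrate and 0.0717% target. The run gives 2.67% and 0.0768%.

The rate constants were chosen freely; no experiment stands behind them.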